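A chain length is a quotient of two amounts, so I looked for these first: the G charged, 0.10 M, and the L that can begin a chain.

| setting | birch | flask |
|---|---|---|
| G | 0.10 M | 0.10 M |
| L | 1.3 mM | 1.3 mM |
| Z | 0.44 mM | 0.22 mM |
| remark | run made earlier |  |
| time |  | 12 min |

birch run (percent of the G charged)

| time / min | E / % | G / % |
|---|---|---|
| 0.333 | 1.7 | 97.5 |
| 0.667 | 5.8 | 92.3 |
| 1.00 | 11.0 | 87.1 |
| 1.33 | 15.9 | 80.6 |
| 1.50 | 18.6 | 78.0 |
| 2.00 | 26.0 | 69.3 |
| 2.50 | 33.2 | 61.7 |

(each reading ± 0.3 percentage points)

- whether the average number of monomer units in a chain (chains begun, living or dead) reaches 80 by 12 min (no / yes)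
- average number of monomer units in a chain (chains begun, living or dead) at 12 min

- the average divides the monomer in chains by the number of chains begun, living and dead together
- what was read earlier has a scatter of 0.3 percentage points, one standard deviation
- the earlier runs do not show the number of chains; that part of a forecast is a guess

The readings showed no count of chains, so I guessed that each Z removes one L, and I called the L charged minus the Z charged the free initiator n, 1.08 mM in the flask. The ratio of the G charged to n, the target degree of polymerisation, came to 92.6, which is 1.97 in powers of ten, against 1.90 for the wanted 80.0. But at 2.50 min the birch run held 33.2% in E out of 38.3% of G consumed, a read share s of 0.867, and s took 0.0621 off that logarithm. So, taking each unit of n as a chain begun and carrying that birch share over to the flask, I reckoned a length of 80.3 for the flask with its G used up, and I committed to a length near that, with the flask at the edge of the wanted one.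

The forecast gave no for reaching the wanted length and 67 for the length, saying “Reaching 80 would need fewer chains than L”. The flask gave yes, with a length of 96.0 at 12 min.

    G + L → D + E (k = 0.210 M⁻¹ s⁻¹)
    G + D → E + D, rate k2*[D]*[G] (k = 5.20 M⁻¹ s⁻¹)
    L → X (k = 0.00320 s⁻¹)
    G → Q (k = 4.20 × 10⁻⁴ s⁻¹)
    L + Z → J (k = 4200 M⁻¹ s⁻¹)

In the flask L met Z with a half-life of 0.75 s, Z held at its charge, far shorter than the 3.6 min of its step to X, and at 1.20 min Z stood at 0% and J at 2.20 × 10⁻⁴ M. At 12.0 min the flask held D at 9.14 × 10⁻⁴ M, X at 1.65 × 10⁻⁴ M and L at 0.0797% of its charge, together 1.08 mM against n of 1.08 mM, so D was 84.6% of n, and with E at 87.8% the length stood at 96.0.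

(The earlier runs and the new flask come from a simulation for substances that don't exist; noise was put on by code.)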